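**Plan**
1. Cuts: (a) the C8–CH2 bond of the methylene bridge, giving the free C8 of the flavanone and an o-quinone methide of the acetyl-methyl-phloroglucinol ring. (b) C3 is taken out of the pyranone ring C4a–C4–C3–C2–O1–C8a, leaving a benzofuran-3(2H)-one that carries C3 as an exocyclic CH2I on C2. (c) The C6–prenyl bond goes back to a 1,1-dimethylallyl ether on the neighbouring 5-O. (d) The C2–C(=O) bond of the furanone goes back to a benzyl ether beside a methyl ester.
2. Enabling feature: C2 bears both the ring oxygen O1 and the phenyl ring, and only C3H2 separates it from the C4 carbonyl. A radical at C2 is therefore doubly stabilised, and a 1,2-acyl shift from C2 to an exocyclic CH2 radical (furanone to pyranone) runs downhill.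
3. Forward order: ring A is bought and its three oxygens are differentiated. The oxygen that is benzylated becomes O1, which fixes prenyl (para to O1) and the free C8 on a furanone that cannot open to a chalcone. Then follow furanone closure with iodomethylation, Claisen shift, ring expansion to the pyranone, MOM removal, and the bridge last.
4. Stereochemistry: the only stereocentre (C2, S) is made in the ring expansion. Both enantiomers of the racemic quaternary iodide collapse to one planar C2 radical, and a homochiral thiol delivers H to its Re face. All later steps are weakly acidic, so the flavanone should not open.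

Key step: step 6

Assumption: the sense of induction of a homochiral thiol on the C2 radical cannot be predicted with certainty, so the route is written for the antipode of the mannose-derived thiol (D or L series) that transfers H to the Re face; the allyl carbonate reagent and 1-(2,4,6-trihydroxy-3-methylphenyl)ethanone are taken as catalogue chemicals.

**Step 1**
Reactants: 1 methyl 2,4,6-trihydroxybenzoate; 2 chloromethyl methyl ether
Product: 3 methyl 2,6-dihydroxy-4-(methoxymethoxy)benzoate
Conditions: MOMCl (1.05 equiv), i-Pr2NEt, CH2Cl2, 0 °C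
Reagents that add atoms: chloromethyl methyl ether, COCCl
Why: Williamson-type O-alkylation; the 4-OH is the most acidic hydroxyl and the only one not hydrogen-bonded to the ester, so one equivalent of MOMCl should react there and keep the molecule symmetric.

**Step 2**
Reactants: 3 methyl 2,6-dihydroxy-4-(methoxymethoxy)benzoate; 4 tert-butyl 2-methylbut-3-en-2-yl carbonate
Product: 5 methyl 2-hydroxy-4-(methoxymethoxy)-6-[(2-methylbut-3-en-2-yl)oxy]benzoate
Conditions: 4 (1.1 equiv), Pd(PPh3)4 (5 mol %), THF, 0 °C
Reagents that add atoms: tert-butyl 2-methylbut-3-en-2-yl carbonate, CC(C)(C)OC(=O)OC(C)(C)C=C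
Why: Tsuji–Trost-type decarboxylative O-allylation; at low temperature the phenoxide attacks the more substituted end of the 1,1-dimethyl-π-allyl palladium complex to give the tertiary ether, and the second hydroxyl, now locked in a hydrogen bond to the ester, should stay free.

**Step 3**
Reactants: 5 methyl 2-hydroxy-4-(methoxymethoxy)-6-[(2-methylbut-3-en-2-yl)oxy]benzoate; 6 benzyl bromide
Product: 7 methyl 2-(benzyloxy)-4-(methoxymethoxy)-6-[(2-methylbut-3-en-2-yl)oxy]benzoate
Conditions: BnBr, Cs2CO3, DMF, rt
Reagents that add atoms: benzyl bromide, BrCc1ccccc1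
Why: Williamson ether synthesis on the last free phenol, run well below the onset of the Claisen shift; this step decides which oxygen becomes O1 of the target.

**Step 4**
Reactants: 7 methyl 2-(benzyloxy)-4-(methoxymethoxy)-6-[(2-methylbut-3-en-2-yl)oxy]benzoate; 8 diiodomethane
Product: 10 rac-2-(iodomethyl)-6-(methoxymethoxy)-4-[(2-methylbut-3-en-2-yl)oxy]-2-phenyl-1-benzofuran-3(2H)-one, via lithium 6-(methoxymethoxy)-4-[(2-methylbut-3-en-2-yl)oxy]-2-phenyl-1-benzofuran-3-olate 9 (not isolated)
Conditions: LDA (2.2 equiv), THF, −78 → 0 °C; then DMPU, CH2I2 (8 equiv), 0 °C → rt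
Reagents that add atoms: diiodomethane, ICI
Why: Dieckmann-type carbanion acylation followed by enolate C-alkylation; LDA, guided by the ester, lithiates the benzylic OCH2, the carbanion attacks the twisted neighbouring ester (5-exo-trig) with loss of methoxide, the second equivalent of base gives the aromatic enolate 9, and the soft electrophile CH2I2 should alkylate its C2 to a racemic quaternary centre.

**Step 5**
Reactants: 10 rac-2-(iodomethyl)-6-(methoxymethoxy)-4-[(2-methylbut-3-en-2-yl)oxy]-2-phenyl-1-benzofuran-3(2H)-one
Product: 11 rac-4-hydroxy-2-(iodomethyl)-6-(methoxymethoxy)-5-(3-methylbut-2-en-1-yl)-2-phenyl-1-benzofuran-3(2H)-one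
Conditions: toluene, 110 °C, Ar, dark
Reagents that add atoms: none
Why: Aromatic Claisen rearrangement ([3,3]); the only open ortho position of the 4-O-allyl ether is C5 (C3a is substituted), the tertiary ether delivers the linear prenyl group, and neither the quaternary C2 nor the ring oxygen can scramble on heating.

**Step 6**
Reactants: 11 rac-4-hydroxy-2-(iodomethyl)-6-(methoxymethoxy)-5-(3-methylbut-2-en-1-yl)-2-phenyl-1-benzofuran-3(2H)-one
Product: 15 (2S)-5-hydroxy-7-(methoxymethoxy)-6-(3-methylbut-2-en-1-yl)-2-phenyl-2,3-dihydro-4H-chromen-4-one, via the (3-oxo-2-phenyl-2,3-dihydrobenzofuran-2-yl)methyl radical 12 (not isolated), via the 1a-phenyl-1a,6b-dihydro-1H-cyclopropa[b]benzofuran-6b-oxyl radical 13 (not isolated), via the 4-oxo-2-phenylchroman-2-yl radical 14 (not isolated)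
Conditions: 1,3-dimethylimidazol-2-ylidene borane (1.3 equiv), 2,3,4,6-tetra-O-acetyl-1-thio-β-D-mannopyranose (10 mol %; or its L antipode, see assumption), V-65 (10 mol %, portions), PhCF3, 0.01 M, 55 °C, Ar
Reagents that add atoms: none
Why: Proposed new method: the NHC-boryl radical abstracts iodine from either enantiomer of 11, the primary radical 12 attacks the C3 carbonyl carbon (3-exo-trig, the only ring closure of the step) to give the cyclopropyloxyl radical 13, and β-scission of the C2–C3 bond shared by the two small rings moves the acyl group from C2 to the CH2 and leaves the six-membered ring with the planar radical 14. The skeletal part is a Dowd–Beckwith one-carbon ring expansion, known for carbocyclic and heterocyclic α-(halomethyl) ketones, and the chain is the known NHC-borane/thiol polarity-reversal reduction of alkyl halides; new is only their union with enantioselective hydrogen transfer from a homochiral thiol, whose closest precedent is the thiol-catalysed enantioselective reduction of ring-embedded α-oxygenated radicals in silane chains. The stereocentre C2 is created when the S–H bond delivers H to the Re face of 14, so the catalyst alone controls it and both enantiomers of 11 should converge on (S)-15. Opening of 13 toward 14 and not back to 12 is secured by O1 and the phenyl group on C2, and acyl migration should win over the slower 1,2-phenyl shift because the 4-OH···O=C3 hydrogen bond makes the carbonyl carbon more electrophilic. High dilution and a catalytic amount of thiol give 12 time to rearrange before it is reduced, and the hydridic B–H bond is polarity-mismatched with the nucleophilic radical 14, so the thiol should be the only effective H donor. The thiyl radical is consumed at once by the borane, which shields the new, weak C2–H bond and the doubly activated prenyl CH2 from re-abstraction.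

**Step 7**
Reactants: 15 (2S)-5-hydroxy-7-(methoxymethoxy)-6-(3-methylbut-2-en-1-yl)-2-phenyl-2,3-dihydro-4H-chromen-4-one
Product: 16 (2S)-5,7-dihydroxy-6-(3-methylbut-2-en-1-yl)-2-phenyl-2,3-dihydro-4H-chromen-4-one [(S)-6-prenylpinocembrin]
Conditions: aq HCl (3 M)/MeOH, 40 °C
Reagents that add atoms: none
Why: Acid-catalysed acetal exchange (MOM cleavage) in methanol, which traps the formaldehyde unit as dimethoxymethane away from the nucleophilic C8; flavanones hold their configuration under mild acid and the prenyl group should tolerate these conditions.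

**Step 8**
Reactants: 17 1-(2,4,6-trihydroxy-3-methylphenyl)ethan-1-one; 18 N,N-dimethylmethyleneiminium iodide
Product: 19 1-{3-[(dimethylamino)methyl]-2,4,6-trihydroxy-5-methylphenyl}ethan-1-one
Conditions: 18 (1.05 equiv), MeCN, 0 °C → rt; aq NaHCO3
Reagents that add atoms: N,N-dimethylmethyleneiminium iodide, C[N+](C)=C.[I-]
Why: Mannich aminomethylation with a preformed iminium salt; the ring has one free position only, so a single regioisomer can form.

**Step 9**
Reactants: 16 (S)-6-prenylpinocembrin; 19 1-{3-[(dimethylamino)methyl]-2,4,6-trihydroxy-5-methylphenyl}ethan-1-one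
Product: 21 (2S)-8-[(3-acetyl-2,4,6-trihydroxy-5-methylphenyl)methyl]-5,7-dihydroxy-6-(3-methylbut-2-en-1-yl)-2-phenyl-2,3-dihydro-4H-chromen-4-one (target), via 2-acetyl-3,5-dihydroxy-4-methyl-6-methylidenecyclohexa-2,4-dien-1-one 20 (not isolated)
Conditions: 19 (1.2 equiv), AcOH/1,4-dioxane (1:4), 45 °C, Ar
Reagents that add atoms: none
Why: o-Quinone methide Friedel–Crafts (Michael-type) alkylation; protonated 19 loses dimethylamine to give 20, whose only carbon partner is C8 of 16, the last free and strongly activated ring position, and the acidic medium keeps the amine protonated so that C2 should not racemise.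

**Compound list**
1 | methyl 2,4,6-trihydroxybenzoate | COC(=O)c1c(O)cc(O)cc1O | starting material
2 | chloromethyl methyl ether | COCCl | starting material
3 | methyl 2,6-dihydroxy-4-(methoxymethoxy)benzoate | COC(=O)c1c(O)cc(OCOC)cc1O | intermediate
4 | tert-butyl 2-methylbut-3-en-2-yl carbonate | CC(C)(C)OC(=O)OC(C)(C)C=C | starting material
5 | methyl 2-hydroxy-4-(methoxymethoxy)-6-[(2-methylbut-3-en-2-yl)oxy]benzoate | COC(=O)c1c(O)cc(OCOC)cc1OC(C)(C)C=C | intermediate
6 | benzyl bromide | BrCc1ccccc1 | starting material
7 | methyl 2-(benzyloxy)-4-(methoxymethoxy)-6-[(2-methylbut-3-en-2-yl)oxy]benzoate | COC(=O)c1c(OCc2ccccc2)cc(OCOC)cc1OC(C)(C)C=C | intermediate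
8 | diiodomethane | ICI | starting material
9 | lithium 6-(methoxymethoxy)-4-[(2-methylbut-3-en-2-yl)oxy]-2-phenyl-1-benzofuran-3-olate (not isolated) | [Li+].[O-]c1c(-c2ccccc2)oc2cc(OCOC)cc(OC(C)(C)C=C)c12 | intermediate
10 | rac-2-(iodomethyl)-6-(methoxymethoxy)-4-[(2-methylbut-3-en-2-yl)oxy]-2-phenyl-1-benzofuran-3(2H)-one | O=C1c2c(OC(C)(C)C=C)cc(OCOC)cc2OC1(CI)c1ccccc1 | intermediate
11 | rac-4-hydroxy-2-(iodomethyl)-6-(methoxymethoxy)-5-(3-methylbut-2-en-1-yl)-2-phenyl-1-benzofuran-3(2H)-one | O=C1c2c(O)c(CC=C(C)C)c(OCOC)cc2OC1(CI)c1ccccc1 | intermediate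
12 | [4-hydroxy-6-(methoxymethoxy)-5-(3-methylbut-2-en-1-yl)-3-oxo-2-phenyl-2,3-dihydro-1-benzofuran-2-yl]methyl radical (not isolated) | O=C1c2c(O)c(CC=C(C)C)c(OCOC)cc2OC1([CH2])c1ccccc1 | intermediate
13 | 6-hydroxy-4-(methoxymethoxy)-5-(3-methylbut-2-en-1-yl)-1a-phenyl-1a,6b-dihydro-1H-cyclopropa[b][1]benzofuran-6b-oxyl radical (not isolated) | [O]C12CC1(c1ccccc1)Oc1cc(OCOC)c(CC=C(C)C)c(O)c12 | intermediate
14 | 5-hydroxy-7-(methoxymethoxy)-6-(3-methylbut-2-en-1-yl)-4-oxo-2-phenylchroman-2-yl radical (not isolated) | O=C1C[C](c2ccccc2)Oc2cc(OCOC)c(CC=C(C)C)c(O)c12 | intermediate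
15 | (2S)-5-hydroxy-7-(methoxymethoxy)-6-(3-methylbut-2-en-1-yl)-2-phenyl-2,3-dihydro-4H-chromen-4-one | O=C1C[C@@H](c2ccccc2)Oc2cc(OCOC)c(CC=C(C)C)c(O)c12 | intermediate
16 | (2S)-5,7-dihydroxy-6-(3-methylbut-2-en-1-yl)-2-phenyl-2,3-dihydro-4H-chromen-4-one | O=C1C[C@@H](c2ccccc2)Oc2cc(O)c(CC=C(C)C)c(O)c12 | intermediate
17 | 1-(2,4,6-trihydroxy-3-methylphenyl)ethan-1-one | CC(=O)c1c(O)cc(O)c(C)c1O | starting material
18 | N,N-dimethylmethyleneiminium iodide | C[N+](C)=C.[I-] | starting material
19 | 1-{3-[(dimethylamino)methyl]-2,4,6-trihydroxy-5-methylphenyl}ethan-1-one | CC(=O)c1c(O)c(C)c(O)c(CN(C)C)c1O | intermediate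
20 | 2-acetyl-3,5-dihydroxy-4-methyl-6-methylidenecyclohexa-2,4-dien-1-one (not isolated) | CC(=O)C1=C(O)C(C)=C(O)C(=C)C1=O | intermediate
21 | (2S)-8-[(3-acetyl-2,4,6-trihydroxy-5-methylphenyl)methyl]-5,7-dihydroxy-6-(3-methylbut-2-en-1-yl)-2-phenyl-2,3-dihydro-4H-chromen-4-one | CC(=O)c1c(O)c(C)c(O)c(Cc2c(O)c(CC=C(C)C)c(O)c3c2O[C@H](c2ccccc2)CC3=O)c1O | target

Total step count: 9. Longest linear sequence: 8 (steps 1–7 and 9).

**Steps most likely to fail**

Step 6 (Proposed new method).
- What may go wrong: poor facial discrimination in the hydrogen transfer to the flat, stabilised C2 radical. The primary radical may be reduced before the acyl shift. An aryloxyl radical may be lost by β-scission. The new C2–H may be abstracted again, with erosion of the enantiomeric purity.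
- Fallback (known chemistry, sets out from 11, returns at 15): the ring expansion is run as a plain Dowd–Beckwith reaction (Bu3SnH by slow addition, AIBN, benzene, 80 °C). This should give racemic 5-hydroxy-7-(methoxymethoxy)-6-prenylflavanone F1.
- F1 is then resolved kinetically by asymmetric transfer hydrogenation (Cp*RhCl[(R,R)-TsDPEN], HCO2H/Et3N, EtOAc, rt). The R enantiomer should be reduced to the cis alcohol (2R,4R)-7-(methoxymethoxy)-6-prenyl-2-phenylchromane-4,5-diol F2, which is removed by chromatography. The ketone left behind is 15.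

Step 4.
- What may go wrong: [1,2]-Wittig rearrangement of the lithiated benzyl ether may compete with acylation. The ambident enolate may be alkylated on oxygen. Residual amide base may destroy diiodomethane.
- Fallback (sets out from 5, returns at 10): the carbanion is made easier to form. 5 is O-alkylated with methyl 2-bromo-2-phenylacetate (K2CO3, DMF, rt) to methyl 2-(2-methoxy-2-oxo-1-phenylethoxy)-4-(methoxymethoxy)-6-[(2-methylbut-3-en-2-yl)oxy]benzoate F3.
- NaOMe in THF/MeOH closes the ring by Dieckmann condensation to methyl 6-(methoxymethoxy)-4-[(2-methylbut-3-en-2-yl)oxy]-3-oxo-2-phenyl-2,3-dihydro-1-benzofuran-2-carboxylate F4.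
- The non-enolisable ester of F4 is cleaved by methoxide in the same pot. An acidic quench then gives 6-(methoxymethoxy)-4-[(2-methylbut-3-en-2-yl)oxy]-2-phenyl-1-benzofuran-3(2H)-one F5.
- Isolated F5 is alkylated separately (CH2I2, Cs2CO3, DMF, rt, Ar) to 10.

Step 9.
- What may go wrong: reversible cleavage of the methylene bridge may scramble it into symmetrical dimers. Liberated amine may open the flavanone to its chalcone, with loss of configuration at C2 and exchange of O1 with the 5-oxygen.
- Fallback (sets out from 16, 17 and 18, returns at 21): the roles of the partners are reversed. 16 is aminomethylated at its only free position with 18 (CH2Cl2, 0 °C, then aq NaHCO3) to (2S)-8-[(dimethylamino)methyl]-5,7-dihydroxy-6-prenyl-2-phenylchroman-4-one F6.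
- Warming F6 with 17 in AcOH/dioxane should release the flavanone-derived quinone methide (2S)-5-hydroxy-8-methylidene-6-prenyl-2-phenyl-2,3-dihydrochromene-4,7-dione F7. The single free ring carbon of 17 traps F7 to give 21.

**Further compounds**
F1 | step 6 | rac-5-hydroxy-7-(methoxymethoxy)-6-(3-methylbut-2-en-1-yl)-2-phenyl-2,3-dihydro-4H-chromen-4-one | O=C1CC(c2ccccc2)Oc2cc(OCOC)c(CC=C(C)C)c(O)c12
F2 | step 6 | (2R,4R)-7-(methoxymethoxy)-6-(3-methylbut-2-en-1-yl)-2-phenylchromane-4,5-diol | O[C@@H]1C[C@H](c2ccccc2)Oc2cc(OCOC)c(CC=C(C)C)c(O)c12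
F3 | step 4 | methyl 2-(2-methoxy-2-oxo-1-phenylethoxy)-4-(methoxymethoxy)-6-[(2-methylbut-3-en-2-yl)oxy]benzoate (racemic) | COC(=O)C(Oc1cc(OCOC)cc(OC(C)(C)C=C)c1C(=O)OC)c1ccccc1
F4 | step 4 | methyl 6-(methoxymethoxy)-4-[(2-methylbut-3-en-2-yl)oxy]-3-oxo-2-phenyl-2,3-dihydro-1-benzofuran-2-carboxylate (racemic) | COC(=O)C1(c2ccccc2)Oc2cc(OCOC)cc(OC(C)(C)C=C)c2C1=O
F5 | step 4 | 6-(methoxymethoxy)-4-[(2-methylbut-3-en-2-yl)oxy]-2-phenyl-1-benzofuran-3(2H)-one (racemic) | O=C1c2c(OC(C)(C)C=C)cc(OCOC)cc2OC1c1ccccc1
F6 | step 9 | (2S)-8-[(dimethylamino)methyl]-5,7-dihydroxy-6-(3-methylbut-2-en-1-yl)-2-phenyl-2,3-dihydro-4H-chromen-4-one | CN(C)Cc1c(O)c(CC=C(C)C)c(O)c2c1O[C@H](c1ccccc1)CC2=O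
F7 | step 9 | (2S)-5-hydroxy-8-methylidene-6-(3-methylbut-2-en-1-yl)-2-phenyl-2,3-dihydrochromene-4,7-dione | C=C1C(=O)C(CC=C(C)C)=C(O)C2=C1O[C@H](c1ccccc1)CC2=O
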